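**Strategy.** The naphthalene is numbered C1 (aryl), C2 (benzyl), C3 (OH), C4 (H), with ring A as the C4a/C5–C8/C8a benzo ring. The plan rests on C4: it carries only hydrogen and is bonded on one side to the ring A fusion carbon C4a and on the other to the hydroxylated C3. It is therefore introduced late, as a one-carbon unit inserted into the aryl–carbonyl bond of a 1-indanone. One operation, Me3SiCHN2/BF3·OEt2 ring expansion, forms C3–C4 and C4–C4a and turns the five-membered ring into the 2-tetralone. The precursor is the tetrabenzylated trans-3-aryl-2-benzyl-6-benzyloxy-5,7-dimethoxyindan-1-one; DDQ aromatisation and hydrogenolysis follow.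

Key step: step 9

Remark 1: The target defines no stereo element; the hindered C1–aryl axis is taken as unspecified, all sp3 stereocentres on the way are racemic, and both are erased in step 10, so the cis/trans purity of 15 and 18 is not critical.
Remark 2: 4-Bromo-3-methoxyphenol (5) is taken as a catalogue compound; it fixes methoxy ortho and benzyloxy para to bromine without a regioselective protection. Compound names use systematic locants; the strategy numbering above is used only where stated.

Step 1
Reactants: 1 syringaldehyde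
Product: 2 4-(benzyloxy)-3,5-dimethoxybenzaldehyde
Conditions: BnBr, K2CO3, DMF, 60 °C
Reagents that add atoms: benzyl bromide, BrCc1ccccc1
Why: Williamson etherification of the acidic para-formyl phenoxide installs a benzyl ether that should survive mild acid, BF3·OEt2 and DDQ and leave only in the final hydrogenolysis.

Step 2
Reactants: 2 4-(benzyloxy)-3,5-dimethoxybenzaldehyde; 3 Meldrum's acid (2,2-dimethyl-1,3-dioxane-4,6-dione)
Product: 4 5-[4-(benzyloxy)-3,5-dimethoxybenzylidene]-2,2-dimethyl-1,3-dioxane-4,6-dione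
Conditions: pyrrolidine (10 mol%), AcOH (10 mol%), toluene, rt
Reagents that add atoms: none
Why: Knoevenagel condensation of a non-enolisable aldehyde with the strongly C–H acidic cyclic malonate should give the doubly activated alkylidene acceptor with loss of water.

Step 3
Reactants: 5 4-bromo-3-methoxyphenol
Product: 6 4-(benzyloxy)-1-bromo-2-methoxybenzene
Conditions: BnBr, K2CO3, acetone, reflux
Reagents that add atoms: benzyl bromide, BrCc1ccccc1
Why: Williamson etherification of the only free phenol gives the aryl bromide with the oxygen pattern already in place.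

Step 4
Reactants: 6 4-(benzyloxy)-1-bromo-2-methoxybenzene; 4 5-[4-(benzyloxy)-3,5-dimethoxybenzylidene]-2,2-dimethyl-1,3-dioxane-4,6-dione
Product: 8 5-{[4-(benzyloxy)-2-methoxyphenyl][4-(benzyloxy)-3,5-dimethoxyphenyl]methyl}-2,2-dimethyl-1,3-dioxane-4,6-dione (racemic), via aryl Grignard reagent 7 (not isolated)
Conditions: 6, Mg, THF, 45 °C; then 4, THF, 0 °C → rt; 1 M HCl work-up
Reagents that add atoms: none
Why: Magnesium insertion into the aryl bromide and uncatalysed 1,4-addition of the Grignard reagent to the alkylidene Meldrum's acid (conjugate addition to a doubly activated alkene whose acylal carbonyls resist 1,2-attack) should forge the diarylmethine carbon, whose single stereocentre forms racemic and needs no control.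

Step 5
Reactants: 8 5-{[4-(benzyloxy)-2-methoxyphenyl][4-(benzyloxy)-3,5-dimethoxyphenyl]methyl}-2,2-dimethyl-1,3-dioxane-4,6-dione (racemic)
Product: 10 3-[4-(benzyloxy)-2-methoxyphenyl]-3-[4-(benzyloxy)-3,5-dimethoxyphenyl]propanoic acid (racemic), via malonic acid 9 (not isolated)
Conditions: pyridine/H2O (10:1), 100 °C
Reagents that add atoms: water, O
Why: Hydrolytic opening of the acylal releases acetone and the resulting malonic acid loses CO2 at this temperature (malonic acid decarboxylation) in a neutral medium that should leave the benzyl ethers alone.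

Step 6
Reactants: 10 3-[4-(benzyloxy)-2-methoxyphenyl]-3-[4-(benzyloxy)-3,5-dimethoxyphenyl]propanoic acid (racemic)
Product: 12 6-(benzyloxy)-3-[4-(benzyloxy)-2-methoxyphenyl]-5,7-dimethoxyindan-1-one (racemic), via mixed anhydride 11 (not isolated)
Conditions: (CF3CO)2O (2.5 equiv), CH2Cl2, 0 °C → rt
Reagents that add atoms: none
Why: Intramolecular Friedel–Crafts acylation through the mixed trifluoroacetic anhydride should close the five-membered ring on ring A at the carbon ortho to one methoxy group and para to the other, whereas the only free ortho position of the other aryl ring is meta to both of its oxygens, and the mild acidity should spare the benzyl ethers.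

Step 7
Reactants: 12 6-(benzyloxy)-3-[4-(benzyloxy)-2-methoxyphenyl]-5,7-dimethoxyindan-1-one (racemic); 13 3,4-bis(benzyloxy)benzaldehyde
Product: 14 (E)-6-(benzyloxy)-3-[4-(benzyloxy)-2-methoxyphenyl]-2-[3,4-bis(benzyloxy)benzylidene]-5,7-dimethoxyindan-1-one (racemic at C3)
Conditions: KOH (0.2 equiv), EtOH/THF, rt
Reagents that add atoms: none
Why: Claisen–Schmidt (crossed aldol) condensation of the indanone C2 methylene with a non-enolisable aldehyde, followed by E1cB dehydration, should give the E alkene with the aryl group anti to the carbonyl.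

Step 8
Reactants: 14 (E)-6-(benzyloxy)-3-[4-(benzyloxy)-2-methoxyphenyl]-2-[3,4-bis(benzyloxy)benzylidene]-5,7-dimethoxyindan-1-one (racemic at C3)
Product: 15 trans-6-(benzyloxy)-3-[4-(benzyloxy)-2-methoxyphenyl]-2-[3,4-bis(benzyloxy)benzyl]-5,7-dimethoxyindan-1-one (racemic)
Conditions: Cu(OAc)2·H2O (5 mol%), 1,2-bis(diphenylphosphino)benzene (5 mol%), (EtO)2MeSiH, t-BuOH, toluene, rt; then DBU (0.2 equiv), rt
Reagents that add atoms: none
Why: Conjugate reduction by a phosphine-ligated copper hydride should deliver hydride to the benzylidene carbon without touching the aryl benzyl ethers or the donor-deactivated ketone, and the epimerisable C2 centre settles trans to the C3 aryl group as the thermodynamic arrangement under DBU equilibration.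

Step 9
Reactants: 15 trans-6-(benzyloxy)-3-[4-(benzyloxy)-2-methoxyphenyl]-2-[3,4-bis(benzyloxy)benzyl]-5,7-dimethoxyindan-1-one (racemic)
Product: 18 trans-4-[4-(benzyloxy)-2-methoxyphenyl]-7-(benzyloxy)-3-[3,4-bis(benzyloxy)benzyl]-6,8-dimethoxy-3,4-dihydronaphthalen-2(1H)-one (racemic), via diazonium betaine 16 (not isolated), via silyl ketone 17 (not isolated)
Conditions: Me3SiCHN2 (1.5 equiv, hexanes), BF3·OEt2 (1.5 equiv), CH2Cl2, −78 → −20 °C; then 1 M HCl, THF, rt
Reagents that add atoms: (trimethylsilyl)diazomethane, C[Si](C)(C)C=[N+]=[N-]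
Why: BF3 activates the indanone C1 carbonyl, the diazo carbon adds to give the β-diazonium alkoxide 16, and a 1,2-shift of ring A carbon C7a from C1 to the diazonium carbon expels N2 to give the α-silyl ketone 17, which is protodesilylated on acidic work-up; the inserted carbon becomes C4 of the target, bonded to C3 (the carbonyl carbon) and to C4a. The closest known reaction type is the Lewis-acid-promoted homologation of aryl ketones with Me3SiCHN2 (a Tiffeneau–Demjanov-type diazoalkane insertion), established for the enlargement of 1-indanones and 1-tetralones by aryl migration. The six-membered ring is not closed by a cyclisation but arises by ring enlargement, one carbon being inserted into the C1–C7a bond of the five-membered ring. No stereocentre is created in the isolated product, since the silicon-bearing carbon ends as CH2, and the trans relationship of the aryl and benzyl groups is carried over unchanged. The step needs migration of the aryl carbon in preference to the secondary alkyl carbon C2, and a single insertion: C7a is ortho to one methoxy group and para to the other, so it should shift through a stabilised phenonium-like transition state, while the bulky silyl group of 17 and the limited amount of diazo reagent should hold back a second homologation.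

Step 10
Reactants: 18 trans-4-[4-(benzyloxy)-2-methoxyphenyl]-7-(benzyloxy)-3-[3,4-bis(benzyloxy)benzyl]-6,8-dimethoxy-3,4-dihydronaphthalen-2(1H)-one (racemic)
Product: 19 4-[4-(benzyloxy)-2-methoxyphenyl]-7-(benzyloxy)-3-[3,4-bis(benzyloxy)benzyl]-6,8-dimethoxynaphthalen-2-ol
Conditions: DDQ (1.05 equiv), 1,4-dioxane, rt → 50 °C
Reagents that add atoms: none
Why: Quinone dehydrogenation: the enol conjugated with ring A should give up hydride from the doubly benzylic C4–H, and loss of the C3 proton aromatises the ring, which erases both stereocentres; plain benzyl ethers should tolerate one equivalent of DDQ.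

Step 11
Reactants: 19 4-[4-(benzyloxy)-2-methoxyphenyl]-7-(benzyloxy)-3-[3,4-bis(benzyloxy)benzyl]-6,8-dimethoxynaphthalen-2-ol
Product: 20 3-(3,4-dihydroxybenzyl)-4-(4-hydroxy-2-methoxyphenyl)-6,8-dimethoxynaphthalene-2,7-diol (CNP0000244.0)
Conditions: H2 (1 atm), 10% Pd/C, EtOAc/MeOH (degassed), rt
Reagents that add atoms: none
Why: Catalytic hydrogenolysis should cleave the four aryl benzyl ethers while methyl ethers, the naphthalene and the diarylmethane C–C bonds are inert at ambient pressure; degassed solvents protect the oxidisable catechol and naphthol.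

**Compound list**

1 | syringaldehyde (4-hydroxy-3,5-dimethoxybenzaldehyde) | COc1cc(C=O)cc(OC)c1O | starting material
2 | 4-(benzyloxy)-3,5-dimethoxybenzaldehyde | COc1cc(C=O)cc(OC)c1OCc1ccccc1 | intermediate
3 | Meldrum's acid (2,2-dimethyl-1,3-dioxane-4,6-dione) | CC1(C)OC(=O)CC(=O)O1 | starting material
4 | 5-[4-(benzyloxy)-3,5-dimethoxybenzylidene]-2,2-dimethyl-1,3-dioxane-4,6-dione | COc1cc(C=C2C(=O)OC(C)(C)OC2=O)cc(OC)c1OCc1ccccc1 | intermediate
5 | 4-bromo-3-methoxyphenol | COc1cc(O)ccc1Br | starting material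
6 | 4-(benzyloxy)-1-bromo-2-methoxybenzene | COc1cc(OCc2ccccc2)ccc1Br | intermediate
7 | [4-(benzyloxy)-2-methoxyphenyl]magnesium bromide | COc1cc(OCc2ccccc2)ccc1[Mg]Br | intermediate (not isolated)
8 | 5-{[4-(benzyloxy)-2-methoxyphenyl][4-(benzyloxy)-3,5-dimethoxyphenyl]methyl}-2,2-dimethyl-1,3-dioxane-4,6-dione (racemic) | COc1cc(OCc2ccccc2)ccc1C(c1cc(OC)c(OCc2ccccc2)c(OC)c1)C1C(=O)OC(C)(C)OC1=O | intermediate
9 | 2-{[4-(benzyloxy)-2-methoxyphenyl][4-(benzyloxy)-3,5-dimethoxyphenyl]methyl}propanedioic acid (racemic) | COc1cc(OCc2ccccc2)ccc1C(c1cc(OC)c(OCc2ccccc2)c(OC)c1)C(C(=O)O)C(=O)O | intermediate (not isolated)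
10 | 3-[4-(benzyloxy)-2-methoxyphenyl]-3-[4-(benzyloxy)-3,5-dimethoxyphenyl]propanoic acid (racemic) | COc1cc(OCc2ccccc2)ccc1C(CC(=O)O)c1cc(OC)c(OCc2ccccc2)c(OC)c1 | intermediate
11 | mixed anhydride of acid 10 and trifluoroacetic acid (racemic) | COc1cc(OCc2ccccc2)ccc1C(CC(=O)OC(=O)C(F)(F)F)c1cc(OC)c(OCc2ccccc2)c(OC)c1 | intermediate (not isolated)
12 | 6-(benzyloxy)-3-[4-(benzyloxy)-2-methoxyphenyl]-5,7-dimethoxyindan-1-one (racemic) | O=C1CC(c2ccc(OCc3ccccc3)cc2OC)c2cc(OC)c(OCc3ccccc3)c(OC)c21 | intermediate
13 | 3,4-bis(benzyloxy)benzaldehyde | O=Cc1ccc(OCc2ccccc2)c(OCc2ccccc2)c1 | starting material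
14 | (E)-6-(benzyloxy)-3-[4-(benzyloxy)-2-methoxyphenyl]-2-[3,4-bis(benzyloxy)benzylidene]-5,7-dimethoxyindan-1-one (racemic at C3) | O=C1/C(=C/c2ccc(OCc3ccccc3)c(OCc3ccccc3)c2)C(c2ccc(OCc3ccccc3)cc2OC)c2cc(OC)c(OCc3ccccc3)c(OC)c21 | intermediate
15 | trans-6-(benzyloxy)-3-[4-(benzyloxy)-2-methoxyphenyl]-2-[3,4-bis(benzyloxy)benzyl]-5,7-dimethoxyindan-1-one (racemic; one enantiomer drawn) | O=C1[C@@H](Cc2ccc(OCc3ccccc3)c(OCc3ccccc3)c2)[C@H](c2ccc(OCc3ccccc3)cc2OC)c2cc(OC)c(OCc3ccccc3)c(OC)c21 | intermediate (key-step precursor)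
16 | BF3-bound β-diazonium alkoxide of 15: indanone C1 carries O–BF3(−) and CH(SiMe3)N2(+); zwitterion; trans at C2/C3; C1 and the silylated carbon unassigned | F[B-](F)(F)OC1(C([N+]#N)[Si](C)(C)C)[C@@H](Cc2ccc(OCc3ccccc3)c(OCc3ccccc3)c2)[C@H](c2ccc(OCc3ccccc3)cc2OC)c2cc(OC)c(OCc3ccccc3)c(OC)c21 | intermediate (not isolated)
17 | 1-(trimethylsilyl) derivative of 18: trans-4-[4-(benzyloxy)-2-methoxyphenyl]-7-(benzyloxy)-3-[3,4-bis(benzyloxy)benzyl]-6,8-dimethoxy-1-(trimethylsilyl)-3,4-dihydronaphthalen-2(1H)-one (C1 unassigned) | O=C1C([Si](C)(C)C)c2c(OC)c(OCc3ccccc3)c(OC)cc2[C@@H](c2ccc(OCc3ccccc3)cc2OC)[C@@H]1Cc1ccc(OCc2ccccc2)c(OCc2ccccc2)c1 | intermediate (not isolated)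
18 | trans-4-[4-(benzyloxy)-2-methoxyphenyl]-7-(benzyloxy)-3-[3,4-bis(benzyloxy)benzyl]-6,8-dimethoxy-3,4-dihydronaphthalen-2(1H)-one (racemic; one enantiomer drawn) | O=C1Cc2c(OC)c(OCc3ccccc3)c(OC)cc2[C@@H](c2ccc(OCc3ccccc3)cc2OC)[C@@H]1Cc1ccc(OCc2ccccc2)c(OCc2ccccc2)c1 | intermediate (key-step product)
19 | 4-[4-(benzyloxy)-2-methoxyphenyl]-7-(benzyloxy)-3-[3,4-bis(benzyloxy)benzyl]-6,8-dimethoxynaphthalen-2-ol | COc1cc(OCc2ccccc2)ccc1-c1c(Cc2ccc(OCc3ccccc3)c(OCc3ccccc3)c2)c(O)cc2c(OC)c(OCc3ccccc3)c(OC)cc12 | intermediate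
20 | 3-(3,4-dihydroxybenzyl)-4-(4-hydroxy-2-methoxyphenyl)-6,8-dimethoxynaphthalene-2,7-diol (CNP0000244.0) | COc1cc(O)ccc1-c1c(Cc2ccc(O)c(O)c2)c(O)cc2c(OC)c(O)c(OC)cc12 | target

**Totals**

Total step count: 11. Longest linear sequence: 10 steps (1, 2, 4, 5, 6, 7, 8, 9, 10, 11 from syringaldehyde).

**Steps most likely to fail**

Step 9 (key step). Three processes could interfere:
- migration of the secondary alkyl carbon C2 instead of the ring A carbon;
- slow addition to a carbonyl that is deactivated by ortho and para methoxy donation and shielded by the ortho methoxy group;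
- a second insertion into the more electrophilic product ketone.

The fallback sets out from 15 and comes back at 18. Wittig methylenation (Ph3PCH3Br, KOt-Bu, THF) would give trans-6-(benzyloxy)-3-[4-(benzyloxy)-2-methoxyphenyl]-2-[3,4-bis(benzyloxy)benzyl]-5,7-dimethoxy-1-methyleneindane F1. Oxidative rearrangement with the trivalent iodine reagent PhI(OH)OTs in MeOH would follow: iodine adds to the terminal CH2, methanol to C1, and the ring A carbon shifts to CH2 as iodobenzene leaves. This would give the ring-enlarged dimethyl ketal trans-4-[4-(benzyloxy)-2-methoxyphenyl]-7-(benzyloxy)-3-[3,4-bis(benzyloxy)benzyl]-2,2,6,8-tetramethoxy-1,2,3,4-tetrahydronaphthalene F2, which aqueous HCl in THF hydrolyses to 18. This is a known way from 1-methylene indanes and tetralins to 2-tetralones and benzosuberones, and it replaces the competition within a betaine by a cationic 1,2-aryl shift.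

Step 10. The freshly formed, electron-rich 2-naphthol may be oxidised further by DDQ (quinone methide formation at the ortho benzyl group, oxidative coupling at the free ortho position), or the diarylmethane CH2 may be oxidised. The fallback sets out from 18 and comes back at 19. O-acetylation of the enol (Ac2O, Et3N, DMAP, CH2Cl2) would give the enol acetate trans-4-[4-(benzyloxy)-2-methoxyphenyl]-7-(benzyloxy)-3-[3,4-bis(benzyloxy)benzyl]-6,8-dimethoxy-3,4-dihydronaphthalen-2-yl acetate F3. DDQ in dioxane would aromatise it to 4-[4-(benzyloxy)-2-methoxyphenyl]-7-(benzyloxy)-3-[3,4-bis(benzyloxy)benzyl]-6,8-dimethoxynaphthalen-2-yl acetate F4, so that the oxygen stays masked as an ester during the oxidation. Methanolysis (K2CO3, MeOH) would then release 19.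

Step 8. Hydride transfer to the congested, donor-substituted benzylidene ketone may be slow, 1,2-reduction may compete, or the exocyclic double bond may migrate into the ring under the basic conditions of step 7 before it is reduced. The fallback sets out from 12 and comes back at 15, bypassing steps 7 and 8. Enolate alkylation (LiN(SiMe3)2, THF, −78 °C; then purchased 3,4-bis(benzyloxy)benzyl chloride, Bu4NI cat., −78 → 0 °C) should introduce the benzyl group anti to the C3 aryl group and give trans-15 directly. No compound outside the list is made (F0).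

**Further compounds**

F1 | step 9 | trans-6-(benzyloxy)-3-[4-(benzyloxy)-2-methoxyphenyl]-2-[3,4-bis(benzyloxy)benzyl]-5,7-dimethoxy-1-methyleneindane (racemic) | C=C1[C@@H](Cc2ccc(OCc3ccccc3)c(OCc3ccccc3)c2)[C@H](c2ccc(OCc3ccccc3)cc2OC)c2cc(OC)c(OCc3ccccc3)c(OC)c21
F2 | step 9 | trans-4-[4-(benzyloxy)-2-methoxyphenyl]-7-(benzyloxy)-3-[3,4-bis(benzyloxy)benzyl]-2,2,6,8-tetramethoxy-1,2,3,4-tetrahydronaphthalene (racemic) | COC1(OC)Cc2c(OC)c(OCc3ccccc3)c(OC)cc2[C@@H](c2ccc(OCc3ccccc3)cc2OC)[C@@H]1Cc1ccc(OCc2ccccc2)c(OCc2ccccc2)c1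
F3 | step 10 | trans-4-[4-(benzyloxy)-2-methoxyphenyl]-7-(benzyloxy)-3-[3,4-bis(benzyloxy)benzyl]-6,8-dimethoxy-3,4-dihydronaphthalen-2-yl acetate (racemic) | CC(=O)OC1=Cc2c(OC)c(OCc3ccccc3)c(OC)cc2[C@@H](c2ccc(OCc3ccccc3)cc2OC)[C@@H]1Cc1ccc(OCc2ccccc2)c(OCc2ccccc2)c1
F4 | step 10 | 4-[4-(benzyloxy)-2-methoxyphenyl]-7-(benzyloxy)-3-[3,4-bis(benzyloxy)benzyl]-6,8-dimethoxynaphthalen-2-yl acetate | COc1cc(OCc2ccccc2)ccc1-c1c(Cc2ccc(OCc3ccccc3)c(OCc3ccccc3)c2)c(OC(C)=O)cc2c(OC)c(OCc3ccccc3)c(OC)cc12
F0 | step 8 | none | none
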